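**Plan**
- Cuts, in order: (a) the bond from ring carbon C1 of the trimethoxyphenyl ring to the carbinol carbon, cut with allylic transposition. This gives an aryl Grignard reagent and an (E)-3-bromoprop-1-enyl ester that already holds the whole diester chain. (b) The enol-ester C–O and CH2–Br bonds, giving acrolein and an acyl bromide. (c) The CH2–O bond of the angelate. (d) The C2–CH2OH bond of the Z hydroxymethylbutenoate.
- Enabling feature: the carbinol carbon carries the benzene ring, an acyloxy oxygen and a terminal vinyl group at once. CH(OCOR)–CH=CH2 is therefore the SN2′ retron of BrCH2–CH=CH–OCOR, the adduct of acrolein and an acyl bromide.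
- Forward order: no ring is built, since the benzene ring is bought as the aryl bromide. The chain grows from but-2-ynoate to the Z hydroxymethylbutenoate, then the angelate diester, the free acid and the bromopropenyl ester. Union with the aryl Grignard reagent is the last step.
- Stereochemistry: the inner Z alkene comes from syn hydroalumination. The Z angelate is bought and is never activated at its acyl carbon. The S centre comes from a chiral copper catalyst in the final step, so no later step can erode it.

Key step: step 7

Assumption: the sense of induction of Taniaphos with an aryl donor cannot be predicted safely, so the ligand enantiomer (both are sold) that sends the aryl group to the Re face of the O-bearing alkene carbon is fixed in a pilot run by correlation with the S alcohol obtained by resolution.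

Step 1
Reactants: 1 but-2-ynoic acid
Product: 2 tert-butyl but-2-ynoate
Conditions: isobutene (excess), conc. H2SO4 (cat.), CH2Cl2, sealed flask, −78 °C to rt
Reagents that add atoms: isobutene, CC(C)=C
Why: Acid-catalysed addition of a carboxylic acid to isobutene (tert-butyl esterification) is routine for alkynoic acids and gives an ester that resists 1,2-reduction in step 2 and can later be removed by acid without touching an angelate.

Step 2
Reactants: 2 tert-butyl but-2-ynoate
Product: 4 tert-butyl (Z)-2-(hydroxymethyl)but-2-enoate, via vinylalane 3 (not isolated)
Conditions: i-Bu2AlH, anhydrous N-methylmorpholine N-oxide, THF, 0 °C; then 2, 0 °C; then paraformaldehyde, 0 °C to rt; sat. aq NH4Cl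
Reagents that add atoms: formaldehyde (charged as paraformaldehyde), C=O
Why: In this vinylalumination the Lewis-base-modified hydride adds H and Al syn across the ynoate with Al at the α-carbon, and the C–Al bond is exchanged for C–CH2OH with retention (or anti to the β-methyl if the allenolate form reacts), so that CH3 should end cis to the ester, which is the Z alkene.

Step 3
Reactants: 4 tert-butyl (Z)-2-(hydroxymethyl)but-2-enoate; 5 angelic acid, (Z)-2-methylbut-2-enoic acid
Product: 6 tert-butyl (Z)-2-({[(Z)-2-methylbut-2-enoyl]oxy}methyl)but-2-enoate
Conditions: PPh3, DIAD (premixed at 0 °C), then 5 and 4, THF, 0 °C to rt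
Reagents that add atoms: none
Why: The Mitsunobu esterification activates the primary allylic alcohol and not the acid, so the angelate never passes through an acyl-activated form prone to Z to E isomerisation, and SN2 attack at the open CH2 should outrun SN2′ attack at the methyl-bearing alkene carbon.

Step 4
Reactants: 6 tert-butyl (Z)-2-({[(Z)-2-methylbut-2-enoyl]oxy}methyl)but-2-enoate
Product: 7 (Z)-2-({[(Z)-2-methylbut-2-enoyl]oxy}methyl)but-2-enoic acid
Conditions: CF3CO2H/CH2Cl2 (1:4), 0 °C to rt
Reagents that add atoms: none
Why: Acidolysis of the tert-butyl ester with loss of isobutene is orthogonal to the primary angelate and should leave both electron-poor Z alkenes unchanged.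

Step 5
Reactants: 7 (Z)-2-({[(Z)-2-methylbut-2-enoyl]oxy}methyl)but-2-enoic acid; 8 acrolein
Product: 11 (E)-3-bromoprop-1-en-1-yl (Z)-2-({[(Z)-2-methylbut-2-enoyl]oxy}methyl)but-2-enoate, via acyl bromide 9 (not isolated), via 1-bromoallyl ester 10 (not isolated)
Conditions: 1-bromo-N,N,2-trimethylprop-1-en-1-amine (1.0 equiv), CH2Cl2, 0 °C; then 8, ZnCl2 (cat.), −20 °C to rt; rapid chromatography to remove the minor Z enol ester
Reagents that add atoms: 1-bromo-N,N,2-trimethylprop-1-en-1-amine, CC(C)=C(Br)N(C)C
Why: The α-bromoenamine forms the acyl bromide under neutral, HBr-free conditions, and addition of an acyl bromide to the acrolein C=O followed by 1,3-shift of bromide is the standard entry to 3-bromopropenyl esters, in which equilibration should favour the conjugated E enol ester.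

Step 6
Reactants: 12 5-bromo-1,2,3-trimethoxybenzene
Product: 13 3,4,5-trimethoxyphenylmagnesium bromide
Conditions: Mg turnings (activated with a crystal of I2), Et2O, reflux; titrated and used as a solution
Reagents that add atoms: magnesium, [Mg]
Why: Grignard formation by insertion of Mg into an aryl bromide is routine, and Et2O is chosen because ethereal Grignard solutions are the ones that work in copper-catalysed allylic substitutions run in CH2Cl2.

Step 7
Reactants: 11 (E)-3-bromoprop-1-en-1-yl (Z)-2-({[(Z)-2-methylbut-2-enoyl]oxy}methyl)but-2-enoate; 13 3,4,5-trimethoxyphenylmagnesium bromide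
Product: 14 (S)-1-(3,4,5-trimethoxyphenyl)prop-2-en-1-yl (Z)-2-({[(Z)-2-methylbut-2-enoyl]oxy}methyl)but-2-enoate (target)
Conditions: CuBr·SMe2 (5 mol %), Taniaphos = 1-[α-(dimethylamino)-2-(diphenylphosphino)benzyl]-2-(diphenylphosphino)ferrocene (6 mol %), CH2Cl2, −78 °C; 13 (1.15 equiv in Et2O) by syringe pump; MeOH, then aq NH4Cl at −78 °C
Reagents that add atoms: none
Why: Proposed new method: transmetalation of 13 to the diphosphine-bound monovalent copper bromide gives a chiral aryl copper–magnesium bromide complex that binds the C=C of 11 anti to the C–Br bond, adds oxidatively in the SN2′ sense to a σ-allyl trivalent copper species at the O-bearing carbon and reductively eliminates at once, which forms the aryl–carbinol C–C bond, moves the alkene to the terminus and expels MgBr2. The closest known reaction types are the copper/Taniaphos-catalysed asymmetric allylic alkylation of 3-bromopropenyl benzoates and cinnamates with alkyl Grignard reagents and the copper-catalysed asymmetric allylic arylation of cinnamyl bromides with aryl Grignard reagents; new is the aryl donor on a γ-acyloxy allyl bromide. No ring is closed. The one new stereocentre is controlled by the ligand alone, which has to shield the Si face of the O-bearing alkene carbon of the E enol ester so that the aryl group arrives on the Re face and gives S. γ over α selectivity is needed and should be secured by the bromide leaving group in non-coordinating CH2Cl2 and by the electron-poor, acyloxy-substituted trivalent copper centre, from which an sp2 carbon ligand eliminates faster than σ–π–σ equilibration to the primary terminus. Chemoselectivity for the allyl bromide over the ester carbonyls and over the 2-(acyloxymethyl)enoate (itself an SN2′ acceptor) is needed and rests on −78 °C, slow addition of only a slight excess of 13, the far better leaving group and the β-methyl groups that slow attack on both enoates.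

**Compound list**
1 | but-2-ynoic acid | CC#CC(=O)O | starting material
2 | tert-butyl but-2-ynoate | CC#CC(=O)OC(C)(C)C | intermediate
3 | tert-butyl (E)-2-(diisobutylalumanyl)but-2-enoate (vinylalane, H and Al cis) | CC(C)(C)OC(=O)/C(=C\C)[Al](CC(C)C)CC(C)C | intermediate
4 | tert-butyl (Z)-2-(hydroxymethyl)but-2-enoate | CC(C)(C)OC(=O)/C(=C\C)CO | intermediate
5 | angelic acid, (Z)-2-methylbut-2-enoic acid | OC(=O)/C(C)=C\C | starting material
6 | tert-butyl (Z)-2-({[(Z)-2-methylbut-2-enoyl]oxy}methyl)but-2-enoate | CC(C)(C)OC(=O)/C(=C\C)COC(=O)/C(C)=C\C | intermediate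
7 | (Z)-2-({[(Z)-2-methylbut-2-enoyl]oxy}methyl)but-2-enoic acid | OC(=O)/C(=C\C)COC(=O)/C(C)=C\C | intermediate
8 | acrolein | C=CC=O | starting material
9 | (Z)-2-({[(Z)-2-methylbut-2-enoyl]oxy}methyl)but-2-enoyl bromide | BrC(=O)/C(=C\C)COC(=O)/C(C)=C\C | intermediate
10 | racemic 1-bromoprop-2-en-1-yl (Z)-2-({[(Z)-2-methylbut-2-enoyl]oxy}methyl)but-2-enoate | C=CC(Br)OC(=O)/C(=C\C)COC(=O)/C(C)=C\C | intermediate
11 | (E)-3-bromoprop-1-en-1-yl (Z)-2-({[(Z)-2-methylbut-2-enoyl]oxy}methyl)but-2-enoate | BrC/C=C/OC(=O)/C(=C\C)COC(=O)/C(C)=C\C | intermediate
12 | 5-bromo-1,2,3-trimethoxybenzene | COc1cc(Br)cc(OC)c1OC | starting material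
13 | 3,4,5-trimethoxyphenylmagnesium bromide | COc1cc([Mg]Br)cc(OC)c1OC | intermediate
14 | (S)-1-(3,4,5-trimethoxyphenyl)prop-2-en-1-yl (Z)-2-({[(Z)-2-methylbut-2-enoyl]oxy}methyl)but-2-enoate | C=C[C@H](OC(=O)/C(=C\C)COC(=O)/C(C)=C\C)c1cc(OC)c(OC)c(OC)c1 | target

Total step count: 7. Longest linear sequence: 6 (steps 1, 2, 3, 4, 5, 7).

**Steps most likely to fail**

**1. Step 7.**
- What may go wrong: aryl transfer may be sluggish. Attack may drift to the primary terminus. Facial selectivity with an aryl donor may be poor. The copper reagent may displace the angelate in the SN2′ sense.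
- Fallback (known chemistry): it sets out from 13 and 8, uses 7, and comes back at 14. Grignard reagent 13 is added 1,2 to acrolein 8 (THF, −78 °C) to give racemic 1-(3,4,5-trimethoxyphenyl)prop-2-en-1-ol F1. A lipase-catalysed kinetic resolution follows (immobilised Candida antarctica lipase B, vinyl acetate, MTBE, rt). It should leave (S)-1-(3,4,5-trimethoxyphenyl)prop-2-en-1-ol F2 untouched while the R enantiomer is converted into (R)-1-(3,4,5-trimethoxyphenyl)prop-2-en-1-yl acetate F3, which is removed by chromatography. Steglich-type esterification of the S alcohol with acid 7 (EDC·HCl, cat. DMAP, CH2Cl2, 0 °C) then gives 14. Here the aryl–carbon bond is made without stereocontrol and the configuration comes from the resolution.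

**2. Step 5.**
- What may go wrong: reversible conjugate addition of bromide to the activated acyl bromide may isomerise the Z alkene. The E/Z control of the new enol ester may be poor. Acrolein may polymerise.
- Fallback: it sets out from 7 and 13 and comes back at 14, and it avoids any acyl halide. Grignard reagent 13 is treated with propargyl bromide (CuBr cat., Et2O/THF, 0 °C, SN2′) to give 1,2,3-trimethoxy-5-(propa-1,2-dien-1-yl)benzene F4. The O–H bond of acid 7 is then added across the terminal allene C=C under rhodium catalysis ([Rh(cod)Cl]2, the DIOP enantiomer that leads to S, cat. Cs2CO3, 1,2-dichloroethane). This known enantioselective hydroacyloxylation of allenes gives branched allylic esters, and here it gives 14 directly by C–O bond formation.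

**3. Step 2.**
- What may go wrong: the ester may be over-reduced. The vinylalane may equilibrate through its allenolate form with loss of alkene geometry. Paraformaldehyde may be taken up too slowly.
- Fallback: it sets out from 2 and comes back at 4. Syn hydrostannation of 2 (Bu3SnH, Pd(PPh3)4, THF, rt) places tin at the α-carbon and gives tert-butyl (E)-2-(tributylstannyl)but-2-enoate F5. Iododestannylation with retention (I2, CH2Cl2, 0 °C) gives tert-butyl (E)-2-iodobut-2-enoate F6. Stille coupling with (tributylstannyl)methanol (Pd(PPh3)4, CuI, DMF, 50 °C) installs the CH2OH group with retention and gives 4.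

**Further compounds**
F1 | step 7 | racemic 1-(3,4,5-trimethoxyphenyl)prop-2-en-1-ol | C=CC(O)c1cc(OC)c(OC)c(OC)c1
F2 | step 7 | (S)-1-(3,4,5-trimethoxyphenyl)prop-2-en-1-ol | C=C[C@H](O)c1cc(OC)c(OC)c(OC)c1
F3 | step 7 | (R)-1-(3,4,5-trimethoxyphenyl)prop-2-en-1-yl acetate | C=C[C@@H](OC(C)=O)c1cc(OC)c(OC)c(OC)c1
F4 | step 5 | 1,2,3-trimethoxy-5-(propa-1,2-dien-1-yl)benzene | C=C=Cc1cc(OC)c(OC)c(OC)c1
F5 | step 2 | tert-butyl (E)-2-(tributylstannyl)but-2-enoate | CC(C)(C)OC(=O)/C(=C\C)[Sn](CCCC)(CCCC)CCCC
F6 | step 2 | tert-butyl (E)-2-iodobut-2-enoate | CC(C)(C)OC(=O)/C(I)=C\C
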